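**Retrosynthetic overview** (flavanone numbering)
- The target is the (2S)-flavanone with OH at C5, C7 and C4', OMe at C3' and prenyl at C6; the last disconnection is removal of three aryl silyl ethers.
- The strategy rests on C2: it is benzylic to ring B and bound to O1, so in the open benzyl aryl ether its two C–H bonds are doubly activated and lie 1,6 to a carbene placed at C3 of an ortho diazoacetyl group on ring A. Enantioselective dirhodium carbene insertion forms C2–C3, closes ring C and sets C2.
- The diazoketone comes from the aryl methyl ketone by detrifluoroacetylative diazo transfer, and the O1–CH2 bond from a Mitsunobu coupling with a vanillin-derived benzyl alcohol.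
- The C6 prenyl group comes from O-prenylation of the one free phenol of bis-silylated 2,4,6-trihydroxyacetophenone followed by a Claisen–Cope shift to the para carbon. This frees O1 and leaves O5 and O7 as silyl ethers, which offer no activated C–H bond to the carbene.
- Rings A and B are bought; ring C is the only ring formed and is formed last.

Key step: step 8

Assumption: one enantiomer of Rh2(PTTL)4 is taken to favour the (2S) product, and that one is used in step 8.

**Route**

Step 1
Reactants: 1 vanillin (4-hydroxy-3-methoxybenzaldehyde)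
Product: 2 4-(tert-butyldimethylsilyloxy)-3-methoxybenzaldehyde
Conditions: TBSCl, imidazole, DMF, rt
Reagents that add atoms: tert-butyldimethylsilyl chloride (TBSCl), CC(C)(C)[Si](C)(C)Cl
Why: Standard silylation of a phenol, which protects the ring B hydroxyl with a group that fluoride removes at the end.

Step 2
Reactants: 2 4-(tert-butyldimethylsilyloxy)-3-methoxybenzaldehyde
Product: 3 [4-(tert-butyldimethylsilyloxy)-3-methoxyphenyl]methanol
Conditions: NaBH4, THF/EtOH, 0 °C
Reagents that add atoms: none
Why: Borohydride reduction of an aryl aldehyde to the primary benzylic alcohol, which at 0 °C should leave the aryl silyl ether in place.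

Step 3
Reactants: 4 1-(2,4,6-trihydroxyphenyl)ethanone (2,4,6-trihydroxyacetophenone, dried)
Product: 5 1-[2,4-bis(tert-butyldimethylsilyloxy)-6-hydroxyphenyl]ethanone
Conditions: TBSCl (2.1 equiv), imidazole, DMF, 0 °C to rt
Reagents that add atoms: tert-butyldimethylsilyl chloride (TBSCl), CC(C)(C)[Si](C)(C)Cl
Why: Phenol silylation in which the para hydroxyl and one of the two equivalent ortho hydroxyls react, while the last ortho hydroxyl is held in a hydrogen bond to the acetyl carbonyl and should stay free, as in the usual bis-protection of this ketone.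

Step 4
Reactants: 5 1-[2,4-bis(tert-butyldimethylsilyloxy)-6-hydroxyphenyl]ethanone; 6 3-methylbut-2-en-1-ol (prenol)
Product: 7 1-[2,4-bis(tert-butyldimethylsilyloxy)-6-(3-methylbut-2-enyloxy)phenyl]ethanone
Conditions: PPh3, DIAD, THF, 0 °C to rt
Reagents that add atoms: none
Why: Mitsunobu etherification of the chelated phenol with a primary allylic alcohol under neutral conditions that spare the aryl silyl ethers and should give the unrearranged prenyl ether.

Step 5
Reactants: 7 1-[2,4-bis(tert-butyldimethylsilyloxy)-6-(3-methylbut-2-enyloxy)phenyl]ethanone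
Product: 10 1-[2,4-bis(tert-butyldimethylsilyloxy)-6-hydroxy-3-(3-methylbut-2-enyl)phenyl]ethanone, via ortho-dienone 8 (not isolated), via para-dienone 9 (not isolated)
Conditions: N,N-diethylaniline, 200 °C, argon
Reagents that add atoms: none
Why: Tandem aromatic Claisen and Cope rearrangement (para-Claisen), in which the first [3,3] shift can reach only the unsubstituted ortho carbon to give the crowded dienone 8, a second [3,3] shift relays the allyl unit to the para carbon as a normal prenyl group in 9, and enolisation should give the phenol with prenyl between the two silyloxy groups and the free hydroxyl para to it.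

Step 6
Reactants: 10 1-[2,4-bis(tert-butyldimethylsilyloxy)-6-hydroxy-3-(3-methylbut-2-enyl)phenyl]ethanone; 3 [4-(tert-butyldimethylsilyloxy)-3-methoxyphenyl]methanol
Product: 11 1-[2,4-bis(tert-butyldimethylsilyloxy)-6-{[4-(tert-butyldimethylsilyloxy)-3-methoxyphenyl]methoxy}-3-(3-methylbut-2-enyl)phenyl]ethanone
Conditions: PPh3, DIAD, THF, 0 °C to rt
Reagents that add atoms: none
Why: Mitsunobu etherification of the single free phenol (the future O1) with the primary benzylic alcohol, which needs no regiocontrol and no base that could move or cleave silyl groups.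

Step 7
Reactants: 11 1-[2,4-bis(tert-butyldimethylsilyloxy)-6-{[4-(tert-butyldimethylsilyloxy)-3-methoxyphenyl]methoxy}-3-(3-methylbut-2-enyl)phenyl]ethanone
Product: 13 2-diazo-1-[2,4-bis(tert-butyldimethylsilyloxy)-6-{[4-(tert-butyldimethylsilyloxy)-3-methoxyphenyl]methoxy}-3-(3-methylbut-2-enyl)phenyl]ethanone, via trifluoroacetyl diketone 12 (not isolated)
Conditions: LiN(SiMe3)2, THF, −78 °C, then CF3CO2CH2CF3; then MsN3, Et3N, H2O (1 equiv), MeCN, rt
Reagents that add atoms: 2,2,2-trifluoroethyl trifluoroacetate, O=C(OCC(F)(F)F)C(F)(F)F (its CF3CO group stays only in 12); methanesulfonyl azide, CS(=O)(=O)N=[N+]=[N-]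
Why: Detrifluoroacetylative diazo transfer, in which the lithium enolate of the methyl ketone is C-acylated by the trifluoroacetate and the activated diketone 12 takes the diazo group from the sulfonyl azide and loses the trifluoroacetyl group as the N-acylsulfonamide.

Step 8
Reactants: 13 2-diazo-1-[2,4-bis(tert-butyldimethylsilyloxy)-6-{[4-(tert-butyldimethylsilyloxy)-3-methoxyphenyl]methoxy}-3-(3-methylbut-2-enyl)phenyl]ethanone
Product: 14 (2S)-5,7-bis(tert-butyldimethylsilyloxy)-2-[4-(tert-butyldimethylsilyloxy)-3-methoxyphenyl]-6-(3-methylbut-2-enyl)-2,3-dihydro-4H-chromen-4-one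
Conditions: Rh2(PTTL)4 (dirhodium tetrakis[N-phthaloyl-tert-leucinate], 2 mol %, its enantiomer chosen to give (2S)-14), 4 Å molecular sieves, CH2Cl2, 0 °C, slow addition of 13
Reagents that add atoms: none
Why: Rh2(PTTL)4 (each rhodium divalent) binds the diazo carbon of 13 and expels N2 to give an electrophilic acceptor-only metal carbene at C3, which inserts into a benzylic C2–H bond of the O1 benzyl ether through a concerted three-centre, hydride-transfer-like transition state and so forms C2–C3. The closest known reaction type is the intramolecular C–H insertion of ortho-alkoxyaryl diazomethyl ketones with chiral dirhodium tetracarboxylates, which gives 2-substituted chroman-4-ones. Ring C closes as a six-membered ring by 1,6-insertion, the carbene carbon and C2 being linked through C4, C4a, C8a and O1, so the atom in the 1,5-position is the ether oxygen and carries no hydrogen. C2 is the only new stereocentre and is set by the catalyst alone, whose pocket of phthalimido groups around the axial carbene site distinguishes the two enantiotopic C2–H bonds of a substrate that has no stereocentre. The step needs C–H insertion to outrun oxonium ylide formation at O1 or at the O5 silyl ether and any attack on the prenyl alkene. The C2–H bond is made hydridic by O1 and by the electron-rich ring B, the lone pairs of O1 are drawn into the acyl-substituted ring A, O5 carries a bulky silyl group with no activated C–H bond within reach, and the prenyl group is meta to the diazoacetyl carbon and cannot reach the carbene.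

Step 9
Reactants: 14 (2S)-5,7-bis(tert-butyldimethylsilyloxy)-2-[4-(tert-butyldimethylsilyloxy)-3-methoxyphenyl]-6-(3-methylbut-2-enyl)-2,3-dihydro-4H-chromen-4-one
Product: 15 (2S)-5,7-dihydroxy-2-(4-hydroxy-3-methoxyphenyl)-6-(3-methylbut-2-enyl)-2,3-dihydro-4H-chromen-4-one (CNP0142940.1)
Conditions: Bu4NF (3.3 equiv), AcOH (3.5 equiv), THF, 0 °C
Reagents that add atoms: none
Why: Fluoride cleavage of the three aryl silyl ethers, buffered with acetic acid so that the freed phenols stay protonated, ring C does not open to the chalcone or quinone methide, C2 keeps its configuration and the prenyl group meets no strong acid.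

**Compound list**

1 | vanillin (4-hydroxy-3-methoxybenzaldehyde) | COc1cc(C=O)ccc1O | starting material
2 | 4-(tert-butyldimethylsilyloxy)-3-methoxybenzaldehyde | COc1cc(C=O)ccc1O[Si](C)(C)C(C)(C)C | intermediate
3 | [4-(tert-butyldimethylsilyloxy)-3-methoxyphenyl]methanol | COc1cc(CO)ccc1O[Si](C)(C)C(C)(C)C | intermediate
4 | 1-(2,4,6-trihydroxyphenyl)ethanone | CC(=O)c1c(O)cc(O)cc1O | starting material
5 | 1-[2,4-bis(tert-butyldimethylsilyloxy)-6-hydroxyphenyl]ethanone | CC(=O)c1c(O)cc(O[Si](C)(C)C(C)(C)C)cc1O[Si](C)(C)C(C)(C)C | intermediate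
6 | 3-methylbut-2-en-1-ol (prenol) | CC(C)=CCO | starting material
7 | 1-[2,4-bis(tert-butyldimethylsilyloxy)-6-(3-methylbut-2-enyloxy)phenyl]ethanone | CC(=O)c1c(OCC=C(C)C)cc(O[Si](C)(C)C(C)(C)C)cc1O[Si](C)(C)C(C)(C)C | intermediate
8 | 2-acetyl-3,5-bis(tert-butyldimethylsilyloxy)-6-(2-methylbut-3-en-2-yl)cyclohexa-2,4-dien-1-one (ortho-dienone, racemic) | CC(=O)C1=C(O[Si](C)(C)C(C)(C)C)C=C(O[Si](C)(C)C(C)(C)C)C(C(C)(C)C=C)C1=O | intermediate
9 | 2-acetyl-3,5-bis(tert-butyldimethylsilyloxy)-4-(3-methylbut-2-enyl)cyclohexa-2,5-dien-1-one (para-dienone, racemic) | CC(=O)C1=C(O[Si](C)(C)C(C)(C)C)C(CC=C(C)C)C(O[Si](C)(C)C(C)(C)C)=CC1=O | intermediate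
10 | 1-[2,4-bis(tert-butyldimethylsilyloxy)-6-hydroxy-3-(3-methylbut-2-enyl)phenyl]ethanone | CC(=O)c1c(O)cc(O[Si](C)(C)C(C)(C)C)c(CC=C(C)C)c1O[Si](C)(C)C(C)(C)C | intermediate
11 | 1-[2,4-bis(tert-butyldimethylsilyloxy)-6-{[4-(tert-butyldimethylsilyloxy)-3-methoxyphenyl]methoxy}-3-(3-methylbut-2-enyl)phenyl]ethanone | CC(=O)c1c(OCc2ccc(O[Si](C)(C)C(C)(C)C)c(OC)c2)cc(O[Si](C)(C)C(C)(C)C)c(CC=C(C)C)c1O[Si](C)(C)C(C)(C)C | intermediate
12 | 1-[2,4-bis(tert-butyldimethylsilyloxy)-6-{[4-(tert-butyldimethylsilyloxy)-3-methoxyphenyl]methoxy}-3-(3-methylbut-2-enyl)phenyl]-4,4,4-trifluorobutane-1,3-dione | O=C(CC(=O)C(F)(F)F)c1c(OCc2ccc(O[Si](C)(C)C(C)(C)C)c(OC)c2)cc(O[Si](C)(C)C(C)(C)C)c(CC=C(C)C)c1O[Si](C)(C)C(C)(C)C | intermediate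
13 | 2-diazo-1-[2,4-bis(tert-butyldimethylsilyloxy)-6-{[4-(tert-butyldimethylsilyloxy)-3-methoxyphenyl]methoxy}-3-(3-methylbut-2-enyl)phenyl]ethanone | [N-]=[N+]=CC(=O)c1c(OCc2ccc(O[Si](C)(C)C(C)(C)C)c(OC)c2)cc(O[Si](C)(C)C(C)(C)C)c(CC=C(C)C)c1O[Si](C)(C)C(C)(C)C | intermediate
14 | (2S)-5,7-bis(tert-butyldimethylsilyloxy)-2-[4-(tert-butyldimethylsilyloxy)-3-methoxyphenyl]-6-(3-methylbut-2-enyl)-2,3-dihydro-4H-chromen-4-one | COc1cc([C@@H]2CC(=O)c3c(cc(O[Si](C)(C)C(C)(C)C)c(CC=C(C)C)c3O[Si](C)(C)C(C)(C)C)O2)ccc1O[Si](C)(C)C(C)(C)C | intermediate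
15 | (2S)-5,7-dihydroxy-2-(4-hydroxy-3-methoxyphenyl)-6-(3-methylbut-2-enyl)-2,3-dihydro-4H-chromen-4-one | COc1cc([C@@H]2CC(=O)c3c(cc(O)c(CC=C(C)C)c3O)O2)ccc1O | target

**Step count**

Total: 9 steps. Longest linear sequence: 7 steps (steps 3 to 9, from compound 4).

**Steps most likely to fail**

1. Step 8. The carbene may add to O1 and the resulting oxonium ylide may undergo a 1,2-benzyl shift to a benzofuranone instead of inserting, and an acceptor-only carbene may discriminate poorly between the two enantiotopic C2–H bonds. The fallback sets the stereocentre by conjugate arylation; it sets out from 10 and comes back at 14. Heating 10 with N,N-dimethylformamide dimethyl acetal should give the enaminone (E)-1-[2,4-bis(tert-butyldimethylsilyloxy)-6-hydroxy-3-(3-methylbut-2-enyl)phenyl]-3-(dimethylamino)prop-2-en-1-one F1. Mild acid (pyridinium p-toluenesulfonate, toluene) should close F1 with loss of dimethylamine to the chromone 5,7-bis(tert-butyldimethylsilyloxy)-6-(3-methylbut-2-enyl)chromen-4-one F2. Commercial (4-hydroxy-3-methoxyphenyl)boronic acid is silylated (TBSCl, imidazole) to [4-(tert-butyldimethylsilyloxy)-3-methoxyphenyl]boronic acid F3. Asymmetric conjugate addition of F3 to F2 with Pd(OCOCF3)2 (divalent palladium) and the enantiomer of the tert-butyl pyridine–oxazoline ligand that delivers the (2S) product, a known route from chromones to enantioenriched flavanones, should give 14.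

2. Step 5. The first dienone may enolise before the Cope shift, leaving a 1,1-dimethylallyl group on the ortho carbon, and silyl groups may migrate or be lost at 200 °C. The fallback replaces the sigmatropic sequence by direct C-alkylation; it sets out from 4 and comes back at 11. Treating 4 with 1-bromo-3-methylbut-2-ene and DBU in THF should give 1-[2,4,6-trihydroxy-3-(3-methylbut-2-enyl)phenyl]ethanone F4, a single regioisomer by symmetry. One equivalent of TBSCl with imidazole should silylate the most acidic para hydroxyl to give 1-[4-(tert-butyldimethylsilyloxy)-2,6-dihydroxy-3-(3-methylbut-2-enyl)phenyl]ethanone F5. Mitsunobu coupling with 3 should take place at the ortho hydroxyl that is not flanked by the prenyl group and give 1-[4-(tert-butyldimethylsilyloxy)-2-hydroxy-6-{[4-(tert-butyldimethylsilyloxy)-3-methoxyphenyl]methoxy}-3-(3-methylbut-2-enyl)phenyl]ethanone F6. TBSOTf with 2,6-lutidine should then silylate the remaining hindered hydroxyl to give 11.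

3. Step 7. C-acylation of the hindered enolate may be incomplete, or the aryl silyl ethers may be cleaved during the aqueous amine stage. The fallback uses no strong base or water; it sets out from 11 and comes back at 13. Heating 11 with N,N-dimethylformamide dimethyl acetal should give the enaminone (E)-1-[2,4-bis(tert-butyldimethylsilyloxy)-6-{[4-(tert-butyldimethylsilyloxy)-3-methoxyphenyl]methoxy}-3-(3-methylbut-2-enyl)phenyl]-3-(dimethylamino)prop-2-en-1-one F7. p-Toluenesulfonyl azide in MeCN should add across the enamine double bond of F7, and the triazoline should fragment to 13 and the N-sulfonylformamidine, the known cleavage of enaminones by sulfonyl azides.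

**Further compounds**

F1 | step 8 | (E)-1-[2,4-bis(tert-butyldimethylsilyloxy)-6-hydroxy-3-(3-methylbut-2-enyl)phenyl]-3-(dimethylamino)prop-2-en-1-one | CN(C)/C=C/C(=O)c1c(O)cc(O[Si](C)(C)C(C)(C)C)c(CC=C(C)C)c1O[Si](C)(C)C(C)(C)C
F2 | step 8 | 5,7-bis(tert-butyldimethylsilyloxy)-6-(3-methylbut-2-enyl)chromen-4-one | O=c1ccoc2cc(O[Si](C)(C)C(C)(C)C)c(CC=C(C)C)c(O[Si](C)(C)C(C)(C)C)c12
F3 | step 8 | [4-(tert-butyldimethylsilyloxy)-3-methoxyphenyl]boronic acid | COc1cc(B(O)O)ccc1O[Si](C)(C)C(C)(C)C
F4 | step 5 | 1-[2,4,6-trihydroxy-3-(3-methylbut-2-enyl)phenyl]ethanone | CC(=O)c1c(O)cc(O)c(CC=C(C)C)c1O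
F5 | step 5 | 1-[4-(tert-butyldimethylsilyloxy)-2,6-dihydroxy-3-(3-methylbut-2-enyl)phenyl]ethanone | CC(=O)c1c(O)cc(O[Si](C)(C)C(C)(C)C)c(CC=C(C)C)c1O
F6 | step 5 | 1-[4-(tert-butyldimethylsilyloxy)-2-hydroxy-6-{[4-(tert-butyldimethylsilyloxy)-3-methoxyphenyl]methoxy}-3-(3-methylbut-2-enyl)phenyl]ethanone | CC(=O)c1c(OCc2ccc(O[Si](C)(C)C(C)(C)C)c(OC)c2)cc(O[Si](C)(C)C(C)(C)C)c(CC=C(C)C)c1O
F7 | step 7 | (E)-1-[2,4-bis(tert-butyldimethylsilyloxy)-6-{[4-(tert-butyldimethylsilyloxy)-3-methoxyphenyl]methoxy}-3-(3-methylbut-2-enyl)phenyl]-3-(dimethylamino)prop-2-en-1-one | CN(C)/C=C/C(=O)c1c(OCc2ccc(O[Si](C)(C)C(C)(C)C)c(OC)c2)cc(O[Si](C)(C)C(C)(C)C)c(CC=C(C)C)c1O[Si](C)(C)C(C)(C)C
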